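The readings were generated by integration on assumed constants, noise included.

At early times Wednesday's flask, charged with more initiator than Monday's, made product faster: 32.4% at 0.625 d against Monday's 8.5% at 1.04 d. Monday's readings then stood at 19.4% of product at 6.00 d, with 79.3% of its starting material still there. You wanted a quick number for these flasks:

| setting | Monday's | Wednesday's | dusk | noon | dawn | spring |
|---|---|---|---|---|---|---|
| starting material | 0.50 M | 0.50 M | 0.50 M | 0.50 M | 0.50 M | 0.50 M |
| reagent | 0.65 M | 0.65 M | 0.650 M | 0.650 M | 0.650 M | 0.650 M |
| initiator | 0.52 mM | 4.6 mM | 6.0 mM | 0.80 mM | 3.4 mM | 2.5 mM |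
| remark | run made earlier | run made earlier |  |  |  |  |
| time |  |  | 8.0 d | 8.0 d | 8.0 d | 8.0 d |

| run | time / d | product / % | starting material / % |
|---|---|---|---|
| Monday's | 0.417 | 2.1 | 96.2 |
| Monday's | 1.04 | 8.5 | 93.3 |
| Monday's | 2.50 | 13.5 | 87.0 |
| Monday's | 6.00 | 19.4 | 79.3 |
| Wednesday's | 0.625 | 32.4 | 65.3 |
| Wednesday's | 2.08 | 70.3 | 26.4 |
| Wednesday's | 4.00 | 87.7 | 10.6 |
| Wednesday's | 6.00 | 96.6 | 5.0 |

(each reading ± 1 percentage point)

1. all flasks from highest to lowest amount of product, in percent of the starting material charged, at 8.0 d (dusk / noon / dawn / spring)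
2. the amount of product, in percent of the starting material charged of the flask you put first, at 8.0 d
3. the amount of product, in percent of the starting material charged of the flask you put last, at 8.0 d

- the numbers in the tables scatter by 1 percentage point (one standard deviation)
- a reading or a percentage of product counts all its forms, free or not

I assumed that each product takes one reagent, so c(reagent) left is c(reagent) charged minus c(product). I then reckoned the burn number: the natural log of c(reagent) charged over c(reagent) left, divided by c(initiator) charged. At 6.00 d Monday's flask gave 0.311 mM⁻¹ and Wednesday's 0.295 mM⁻¹, although Wednesday's held 8.85 times as much initiator. So I followed this one number.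

Wednesday's stood at 0.169 mM⁻¹ at 2.08 d and 0.244 mM⁻¹ at 4.00 d. The second span therefore added 0.443 of what the first had added, and I let each later span shrink by that factor. Carried from the mean of the two values at 6.00 d to 8.0 d, the burn number, reagent's log loss per initiator charged, came to 0.319 mM⁻¹.

That gave me noon 29.3%, spring 71.5% and dawn 86.1%. Dusk's sum asked for 0.554 M of reagent, more than the 0.50 M of starting material, so I capped dusk at that charge.

The forecast read dusk > dawn > spring > noon, with 99.3% first and 32.6% last, on the ground that “Loss of active initiator in proportion to conversion does fit”. My order was the same, and my noon stood lower.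

The flasks gave dusk > dawn > spring > noon: dusk 98.3%, dawn 85.9%, spring 72.2%, noon 30.5%.

    initiator → 2 initiating radical (k = 4.16 × 10⁻⁶ s⁻¹)
    starting material + initiating radical → capped initiator + first chain carrier (k = 51300 M⁻¹ s⁻¹)
    reagent + first chain carrier → product + second chain carrier (k = 927 M⁻¹ s⁻¹)
    starting material + second chain carrier → by-product + first chain carrier (k = 5080 M⁻¹ s⁻¹)
    first chain carrier → ended carrier (k = 5.17 s⁻¹)
    2 first chain carrier → ended chains A (k = 2.70 × 10⁷ M⁻¹ s⁻¹)
    2 second chain carrier → ended chains B (k = 4.00 × 10⁸ M⁻¹ s⁻¹)
    crystals ⇌ product, rate k8*(cs8 - [product]) while solid is left; crystals form when [product] > cs8 (solubility = 0.200 M, k = 9.95 × 10⁻⁴ s⁻¹)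

In noon, the step from reagent and first chain carrier to product had 49% of its turnover up to 8.0 d behind it by 1.60 d, and at 8.0 d initiator was down to 5.6% of its charge, with 69% of the starting material still there. In dusk, starting material reached 0% by 8.0 d, with 24% of the reagent left. Noon's remaining reagent gives a burn number of 0.334 mM⁻¹ against my 0.319 mM⁻¹. For noon's recipe with 0.0032 M of initiator, that 0.319 mM⁻¹ gives 83.2% of product, and the flask stood at 83.2%.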